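**Strategy.** The route rests on disconnecting the C3–C3a bond of the dihydrofuran ring. An aryl radical generated at C3a, the ring-A carbon ortho to the ether oxygen O1, closes 5-exo onto the vinyl group of an enantioenriched aryl 1-arylallyl ether. In one operation this forms the five-membered ring, sets C3 trans to the existing C2 stereocentre and turns the alkene terminus into the C3 methyl group. The precursor is an acyclic iodoaryl ether, made by iridium-catalysed asymmetric allylic etherification of methyl 5-iodoferulate with a cinnamyl carbonate. The step exploits the O1–C2–C3–C3a array, in which C3a lies ortho to oxygen and C3 carries only a methyl group.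

Key step: step 4

Remarks and assumptions on the chemistry:
- Benzofuran numbering (O1, C2, C3, C3a, C4–C7, C7a) is used; the target is the trans-(2S,3S) isomer.
- The (Sa,Sc,Sc)-configured phosphoramidite is assumed to deliver the (S)-ether in step 3, by analogy with the usual sense of induction of this catalyst class with cinnamyl carbonates. If a test reaction shows the opposite sense, the enantiomeric ligand is used.
- 5-Iodovanillin (1) and 3,4-dimethoxycinnamyl alcohol (3) are taken as catalogue compounds.

Step 1
Reactants: 1 5-iodovanillin (4-hydroxy-3-iodo-5-methoxybenzaldehyde)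
Product: 2 methyl (E)-3-(4-hydroxy-3-iodo-5-methoxyphenyl)prop-2-enoate (methyl 5-iodoferulate)
Conditions: Ph3P=CHCO2Me (2.2 equiv), toluene, 90 °C
Reagents that add atoms: methyl (triphenylphosphoranylidene)acetate, COC(=O)C=P(c1ccccc1)(c1ccccc1)c1ccccc1
Why: Wittig olefination with a stabilised ylide is E-selective and tolerates the free phenol when the ylide is used in excess and the mixture is heated.

Step 2
Reactants: 3 (E)-3-(3,4-dimethoxyphenyl)prop-2-en-1-ol (3,4-dimethoxycinnamyl alcohol)
Product: 4 (E)-3-(3,4-dimethoxyphenyl)prop-2-en-1-yl methyl carbonate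
Conditions: ClCO2Me, pyridine, CH2Cl2, 0 °C
Reagents that add atoms: methyl chloroformate, COC(=O)Cl
Why: Acylation of the primary allylic alcohol with a chloroformate gives the carbonate leaving group needed for allyl–metal chemistry.

Step 3
Reactants: 2 methyl 5-iodoferulate; 4 (E)-3-(3,4-dimethoxyphenyl)prop-2-en-1-yl methyl carbonate
Product: 6 methyl (E)-3-{4-[(1S)-1-(3,4-dimethoxyphenyl)prop-2-en-1-yloxy]-3-iodo-5-methoxyphenyl}prop-2-enoate, via sodium aryloxide 5 (not isolated)
Conditions: NaH, THF, 0 °C; then 4, [Ir(cod)Cl]2 (2 mol %), (Sa,Sc,Sc)-BINOL N,N-bis(1-phenylethyl)phosphoramidite (4 mol %, pre-activated with n-PrNH2), THF, rt; chromatography on Et3N-deactivated silica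
Reagents that add atoms: none
Why: In this iridium-catalysed asymmetric allylic etherification the allyliridium complex formed by loss of methyl carbonate is attacked by the aryloxide at its aryl-substituted terminus, the phosphoramidite controls the face so that the branched (S)-ether should form, and the liberated methoxide is degenerate toward the methyl ester.

Step 4
Reactants: 6 methyl (E)-3-{4-[(1S)-1-(3,4-dimethoxyphenyl)prop-2-en-1-yloxy]-3-iodo-5-methoxyphenyl}prop-2-enoate
Product: 7 methyl (E)-3-[(2S,3S)-2-(3,4-dimethoxyphenyl)-7-methoxy-3-methyl-2,3-dihydro-1-benzofuran-5-yl]prop-2-enoate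
Conditions: Bu3SnH (1.3 equiv), Et3B (0.2 equiv), trace air, toluene (0.02 M), 0 °C; minor cis isomer removed by chromatography
Reagents that add atoms: none
Why: Ethyl radicals from Et3B and oxygen start a chain in which the Bu3Sn radical abstracts iodine from 6 to give the aryl sigma radical at C3a, which adds 5-exo-trig to the internal vinyl carbon (forming C3a–C3), and the resulting primary radical takes hydrogen from Bu3SnH so that the exocyclic carbon becomes the C3 methyl group. The closest known reaction type is the tin hydride mediated aryl radical cyclisation of 2-halophenyl allyl ethers to 3-methyl-2,3-dihydrobenzofurans. The dihydrofuran ring is closed in the 5-exo-trig mode, which is kinetically preferred over 6-endo closure for this short oxygen tether. The new C3 centre is controlled by the C2 centre: in the chair-like transition-state model for 5-hexenyl radical closures the alkene lies perpendicular to the forming ring with C2–H eclipsing the double bond, so the =CH2 terminus turns away from the C2 aryl group and the trans-(2S,3S) isomer should predominate. The step needs chemoselectivity for the C–I bond over the cinnamate and for the five-membered over the ring-expanded product; iodine abstraction and the intramolecular closure should outrun stannyl or alkyl radical addition to the acrylate, and a moderate stannane concentration suppresses neophyl-type rearrangement. The low temperature protects the ionisable benzylic allylic aryl ether and should sharpen the facial preference.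

Step 5
Reactants: 7 methyl (E)-3-[(2S,3S)-2-(3,4-dimethoxyphenyl)-7-methoxy-3-methyl-2,3-dihydro-1-benzofuran-5-yl]prop-2-enoate
Product: 9 (E)-3-[(2S,3S)-2-(3,4-dimethoxyphenyl)-7-methoxy-3-methyl-2,3-dihydro-1-benzofuran-5-yl]prop-2-en-1-ol (target), via enal 8 (not isolated)
Conditions: i-Bu2AlH (2.5 equiv), CH2Cl2, −78 °C; aq. potassium sodium tartrate
Reagents that add atoms: none
Why: i-Bu2AlH reduces the α,β-unsaturated methyl ester by 1,2-hydride addition, through the enal, to the (E)-allylic alcohol at low temperature without touching the benzylic ether or the two stereocentres.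

**Compound list**
1 | 5-iodovanillin (4-hydroxy-3-iodo-5-methoxybenzaldehyde) | COc1cc(C=O)cc(I)c1O | starting material
2 | methyl (E)-3-(4-hydroxy-3-iodo-5-methoxyphenyl)prop-2-enoate | COC(=O)/C=C/c1cc(I)c(O)c(OC)c1 | intermediate
3 | (E)-3-(3,4-dimethoxyphenyl)prop-2-en-1-ol | COc1ccc(/C=C/CO)cc1OC | starting material
4 | (E)-3-(3,4-dimethoxyphenyl)prop-2-en-1-yl methyl carbonate | COC(=O)OC/C=C/c1ccc(OC)c(OC)c1 | intermediate
5 | sodium 2-iodo-6-methoxy-4-[(E)-3-methoxy-3-oxoprop-1-enyl]phenolate | COC(=O)/C=C/c1cc(I)c([O-])c(OC)c1.[Na+] | intermediate (not isolated)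
6 | methyl (E)-3-{4-[(1S)-1-(3,4-dimethoxyphenyl)prop-2-en-1-yloxy]-3-iodo-5-methoxyphenyl}prop-2-enoate | COc1ccc([C@H](C=C)Oc2c(OC)cc(/C=C/C(=O)OC)cc2I)cc1OC | intermediate
7 | methyl (E)-3-[(2S,3S)-2-(3,4-dimethoxyphenyl)-7-methoxy-3-methyl-2,3-dihydro-1-benzofuran-5-yl]prop-2-enoate | COc1ccc([C@H]2Oc3c(OC)cc(/C=C/C(=O)OC)cc3[C@@H]2C)cc1OC | intermediate
8 | (E)-3-[(2S,3S)-2-(3,4-dimethoxyphenyl)-7-methoxy-3-methyl-2,3-dihydro-1-benzofuran-5-yl]prop-2-enal | COc1ccc([C@H]2Oc3c(OC)cc(/C=C/C=O)cc3[C@@H]2C)cc1OC | intermediate (not isolated)
9 | (E)-3-[(2S,3S)-2-(3,4-dimethoxyphenyl)-7-methoxy-3-methyl-2,3-dihydro-1-benzofuran-5-yl]prop-2-en-1-ol | COc1ccc([C@H]2Oc3c(OC)cc(/C=C/CO)cc3[C@@H]2C)cc1OC | target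

**Total step count:** 5. **Longest linear sequence:** 4 steps (1 → 2 → 6 → 7 → 9).

**Steps most likely to fail**

Step 3. What may go wrong: slow attack of the doubly ortho-substituted, weakly nucleophilic aryloxide on the allyliridium intermediate, leading to linear ether, and re-ionisation of the electron-rich benzylic aryl ether under the catalyst with erosion of branched selectivity and enantiopurity. Fallback: the stereocentre is set with a small oxygen nucleophile and the hindered C–O bond is then made by inversion. The fallback sets out from carbonate 4. Iridium-catalysed allylic hydroxylation with KHCO3 as hydroxide equivalent, using [Ir(cod)Cl]2 and the enantiomeric (Ra,Rc,Rc) ligand, should give (R)-1-(3,4-dimethoxyphenyl)prop-2-en-1-ol F1. Mitsunobu coupling of this alcohol with phenol 2 (PPh3, DIAD, toluene, 0 °C) inverts the carbinol centre and comes back to the route at ether 6.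

Step 4. What may go wrong: insufficient facial selectivity in the radical closure, giving too much cis isomer, or ionisation of the labile ether before closure. Fallback: C3 is set first under catalyst control and the ring is closed at O1–C2 under thermodynamic control. The fallback sets out from phenol 2.
- MOMCl and i-Pr2NEt give methyl (E)-3-[3-iodo-5-methoxy-4-(methoxymethoxy)phenyl]prop-2-enoate F2.
- Zinc insertion (Zn dust, LiCl, THF) gives the arylzinc iodide F3 (not isolated).
- Enantioconvergent Negishi coupling of this reagent with racemic 2-bromo-1-(3,4-dimethoxyphenyl)propan-1-one (NiCl2(glyme), chiral pybox ligand of the series that gives the S product, glyme/THF, −30 °C) should give the (S)-configured α-aryl ketone F4.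
- NaBH4 in MeOH at 0 °C gives the benzylic alcohol F5 as both carbinol epimers.
- HCl in MeOH removes the methoxymethyl group and closes the ring through the benzylic cation. Both epimers should converge on the trans product, and the sequence comes back to the route at ester 7.

Step 1. What may go wrong: deprotonation of the acidic iodophenol by the ylide, which deactivates the aldehyde as its phenoxide and stalls the olefination. Fallback: a Knoevenagel–Doebner condensation, which tolerates free phenols. It sets out from aldehyde 1, which is heated with methyl hydrogen malonate, pyridine and catalytic piperidine at 90 °C. The benzylidene malonic half ester F6 (not isolated) decarboxylates in the flask, and the sequence comes back to the route at ester 2.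

**Further compounds**
F1 | step 3 | (R)-1-(3,4-dimethoxyphenyl)prop-2-en-1-ol | COc1ccc([C@@H](C=C)O)cc1OC
F2 | step 4 | methyl (E)-3-[3-iodo-5-methoxy-4-(methoxymethoxy)phenyl]prop-2-enoate | COCOc1c(I)cc(/C=C/C(=O)OC)cc1OC
F3 | step 4 | {2-methoxy-6-... aryl}zinc iodide: [3-methoxy-2-(methoxymethoxy)-5-[(E)-3-methoxy-3-oxoprop-1-enyl]phenyl]zinc iodide (not isolated) | COCOc1c([Zn]I)cc(/C=C/C(=O)OC)cc1OC
F4 | step 4 | methyl (E)-3-{3-[(2S)-1-(3,4-dimethoxyphenyl)-1-oxopropan-2-yl]-5-methoxy-4-(methoxymethoxy)phenyl}prop-2-enoate | COCOc1c(OC)cc(/C=C/C(=O)OC)cc1[C@H](C)C(=O)c1ccc(OC)c(OC)c1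
F5 | step 4 | methyl (E)-3-{3-[(2S)-1-(3,4-dimethoxyphenyl)-1-hydroxypropan-2-yl]-5-methoxy-4-(methoxymethoxy)phenyl}prop-2-enoate (both carbinol epimers) | COCOc1c(OC)cc(/C=C/C(=O)OC)cc1[C@H](C)C(O)c1ccc(OC)c(OC)c1
F6 | step 1 | 2-[(4-hydroxy-3-iodo-5-methoxyphenyl)methylidene]propanedioic acid monomethyl ester (alkene geometry not fixed; not isolated) | COC(=O)C(=Cc1cc(I)c(O)c(OC)c1)C(=O)O
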